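## The problem

Target 13 is a flavone: benzo ring A is fused to the 4-pyranone ring C, and aryl ring B sits on C2. It has no stereocentre, so the task is one of regiochemistry: eight oxygens must be placed, and two phenols must end up free beside five methyl ethers. Ring A carries oxygen at C5, C6, C7 and C8a (O1) with C8 bare; ring B carries oxygen at C2', C3', C4' and C6' with C5' bare. Ring B is therefore di-ortho-substituted and the C2–C1' bond is crowded, so that bond is better carried in an open chain than made late by cross-coupling. The pyranone can be opened at C2 by hydroxide or amines, and vicinal trimethoxyarenes lose methyl groups to strong Lewis or protic acids, so the late steps must be mild and the one demethylation must be directed. The feature that makes the key step possible is a hidden symmetry. Counted from the carbon that bears the three-carbon bridge (C4a in ring A, C1' in ring B), both rings have oxygen at positions 2, 3, 4 and 6 and hydrogen at position 5. If O1–C8a is cut and the oxygens at C8a and C6' are both written as bromine, the C2–C3–C4 chain carries two identical 6-bromo-2,3,4-trimethoxyphenyl groups. The only remaining difference between the rings, 5-OH against 2'-OMe, lies at the one methoxy group that the C4 carbonyl can single out by chelation.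

## Retrosynthesis

**13 ⇒ 12.** The O–CH3 bond at C5 is cut first. Carrying the C5 oxygen under its own protecting group from the start would make ring A differ from ring B and destroy the symmetry. The precursor 12 has six methyl ethers of one kind and a single free hydroxyl at C6'. The forward step must remove exactly one methyl group, which calls for a Lewis acid that is held by the C4 carbonyl and reaches only the peri methoxy group.

**12 ⇒ 11 ⇒ 10.** The C6'–O bond is traced back to C6'–B in boronate 11 and to C6'–Br in bromoflavone 10. A protected phenol on ring B would need a second, separately built arene. A bromide at C6' is the same group that the ring closure needs at C8a, so both functions come from one substituent. The forward steps must borylate a hindered, electron-rich aryl bromide and oxidise the boronate without opening the pyranone.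

**10 ⇒ 9.** Ring C is opened at O1–C8a. Cutting O1–C2 instead (cyclodehydration of a phenolic diketone) needs a free phenol on one ring only. Cutting C4–C4a (acylation of an aryl enol ether) needs strong acid and also makes the rings unlike. With bromine at C8a, the chosen cut leads to diketone 9, which has one ring fewer, a mirror plane and two identical aryl groups. The forward reaction must join an enol oxygen to an aryl carbon, use only one of the two bromides and avoid C-arylation.

**9 ⇒ 8 ⇒ 6 + 3.** After one carbonyl of 9 is lowered to the carbinol of 8, the bond between the central carbon and the carbinol carbon is cut as an aldol. The neighbouring choice is acylation of the enolate of 6 with an acid chloride. It costs two more operations (oxidation to the acid, activation) and, with a di-ortho-substituted acid chloride, risks O-acylation. The aldol uses aldehyde 3 as it is, and both halves of 9 then derive from 3. The forward steps must give a clean crossed aldol and oxidise the β-hydroxy ketone without dehydration.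

**6 ⇒ 5 ⇒ 3 + 4.** The methyl–carbonyl bond is cut, giving aldehyde 3 and methylmagnesium bromide 4 by way of alcohol 5. Direct Friedel–Crafts acetylation of 1 would save a step on this branch. It needs Lewis acids that tend to strip the methoxy group next to the new ketone, and it would still leave 3 to be made for the other half. The forward steps are a Grignard addition that leaves the aryl bromide alone and a neutral oxidation.

**3 ⇒ 1 + 2.** The aryl–CHO bond is cut. Bromoarene 1 has two free positions that are equivalent, each ortho and para to a methoxy group, so formylation with 2 can give only one aldehyde. This single substitution fixes all five substituents of both rings.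

## Roads not taken

Alternative 1: Ring A is introduced as an aryne, so that O1–C8a and C4–C4a are made together. Fluoride (CsF) would release the aryne from silylaryl triflate A2. The carboxylate of ring B propiolic acid A3 adds to it, and the aryl anion so formed takes the acyl group from oxygen to give ortho-hydroxyaryl ynone A1. A 6-endo cyclisation and hydrogenolysis of the benzyl ether would then reach 12.
- Merits: two skeletal bonds form in one step. The methoxy group next to the aryne bond should steer the oxygen nucleophile to the remote carbon, which is the orientation ring A needs. The C6' oxygen is present from the start, so debenzylation replaces the two-step bromide-to-phenol conversion of the chosen plan, a real advantage.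
- Weak points: A2 and A3 are two different multistep building blocks, and A3 needs a ring B with one of four oxygens differentiated. Arylpropiolic acids decarboxylate readily under basic fluoride conditions. Protonation of the aryl anion competes with acyl transfer and gives an aryl ester. Ring closure of A1 can go 5-exo to an aurone.
- Comparison: the chosen plan needs a palladium step that this route avoids. Against that, one commercial arene supplies every aromatic carbon, and the key step has no regiochemical question.

Alternative 2: O1–C8a is cut as in the chosen plan, but ring B arrives as 4-hydroxycoumarin A5, whose lactone oxygen is the future C6' oxygen. A5 would be acylated at C3 by bromoaroyl chloride A6, and the 4-oxygen would then displace the bromide with CuI and K2CO3 to give the lactone-bridged flavone A4. Opening the lactone to flavone-3-carboxylic acid A7 and decarboxylation would give 12.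
- Merits: the ring closure is of the same reliable type. The C6' oxygen is built in and masked, so no borylation and oxidation are needed.
- Weak points: two aromatic building blocks are required. Hindered acid chlorides usually acylate 4-hydroxycoumarins on oxygen first, so a rearrangement is needed. The decisive weakness is removal of the bridge: hydroxide must open the lactone of A4 without attacking C2 of a pyranone activated by two carbonyl groups, and A7 must then lose CO2 on heating.
- Comparison: the key bond formation is equal in quality. The route is no shorter, and it trades the palladium step for a bridge excision that is harder to defend.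

Alternative 3: Ring C is closed at C4–C4a. Phenol A10 would add to ring B propiolate A11, and saponification would give the Z-aryloxyacrylic acid A9. Activation with trifluoroacetic anhydride or P2O5 in methanesulfonic acid would acylate the aryloxy ring to give benzyloxyflavone A8, and hydrogenolysis would give 12.
- Merits: A10 is a cheap symmetrical phenol with two equivalent, strongly activated ortho positions, so the closure is regiochemically unambiguous and needs no metal. Ring A requires no synthesis, which is better than the chosen plan on that side.
- Weak points: A11 is a multistep ring B fragment with a differentiated oxygen. Addition of a phenol to a di-ortho-substituted arylpropiolate is hindered, and only the Z isomer can close. The strongly acidic medium threatens the benzyl ether (cleavage and benzylation of the electron-rich rings) and the aryl enol ether (hydrolysis).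
- Comparison: the chosen plan closes ring C under weak base with copper, conditions that its hexamethoxy substrate tolerates. It builds both rings from one aldehyde, at the price of the late bromide-to-phenol conversion.

Key step: step 6

Assumptions:
- Diketone 9 is drawn as the diketo tautomer, although it should exist mainly as the chelated enol.
- Alcohols 5 and 8 are racemic, and their stereocentres are removed by the oxidations that follow.
- In step 1 the aldehyde oxygen is taken to come from water on hydrolytic work-up.
- 1-(6-Hydroxy-2,3,4-trimethoxyphenyl)ethan-1-one F3, used only in one fallback, is taken to be purchasable.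

## Route

Step 1
Reactants: 1 5-bromo-1,2,3-trimethoxybenzene; 2 dichloromethyl methyl ether
Product: 3 6-bromo-2,3,4-trimethoxybenzaldehyde
Conditions: TiCl4 (2 equiv), CH2Cl2, −10 to 0 °C; then ice-water
Reagents that add atoms: dichloromethyl methyl ether 2, COC(Cl)Cl (formyl carbon); water, O (carbonyl oxygen on hydrolysis)
Why: Rieche formylation; the two free positions of 1 are equivalent and each is ortho and para to a methoxy group, so only one aldehyde can form, and the new formyl group deactivates the ring against a second substitution.

Step 2
Reactants: 3 6-bromo-2,3,4-trimethoxybenzaldehyde; 4 methylmagnesium bromide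
Product: 5 racemic 1-(6-bromo-2,3,4-trimethoxyphenyl)ethan-1-ol
Conditions: MeMgBr (1.2 equiv), THF, 0 °C; then aq. NH4Cl
Reagents that add atoms: methylmagnesium bromide 4, C[Mg]Br (methyl group)
Why: Grignard addition to an aldehyde; MeMgBr does not exchange with an aryl bromide at 0 °C, and the carbinol centre forms as a racemate that step 3 removes.

Step 3
Reactants: 5 racemic 1-(6-bromo-2,3,4-trimethoxyphenyl)ethan-1-ol
Product: 6 1-(6-bromo-2,3,4-trimethoxyphenyl)ethan-1-one
Conditions: Dess–Martin periodinane (1.3 equiv), CH2Cl2, 0 °C to rt
Reagents that add atoms: none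
Why: Dess–Martin oxidation of a secondary benzylic alcohol to the aryl methyl ketone under near-neutral conditions that leave the aryl bromide and the methyl ethers untouched.

Step 4
Reactants: 6 1-(6-bromo-2,3,4-trimethoxyphenyl)ethan-1-one; 3 6-bromo-2,3,4-trimethoxybenzaldehyde
Product: 8 racemic 1,3-bis(6-bromo-2,3,4-trimethoxyphenyl)-3-hydroxypropan-1-one, via lithium enolate 7 (not isolated)
Conditions: LiN(SiMe3)2 (1.1 equiv), THF, −78 °C; then 3, −78 °C; AcOH quench at −78 °C
Reagents that add atoms: none
Why: Directed crossed aldol addition of a preformed lithium enolate; 3 has no α-hydrogen and 6 is fully enolised before 3 is added, so only the cross product can form, and the cold acidic quench should prevent retro-aldol and dehydration; the carbinol centre is racemic and is removed in step 5.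

Step 5
Reactants: 8 racemic 1,3-bis(6-bromo-2,3,4-trimethoxyphenyl)-3-hydroxypropan-1-one
Product: 9 1,3-bis(6-bromo-2,3,4-trimethoxyphenyl)propane-1,3-dione
Conditions: IBX (2.5 equiv), EtOAc, 75 °C
Reagents that add atoms: none
Why: IBX oxidation of a β-hydroxy ketone to the 1,3-diketone, an established use of this reagent that stops at the diketone; the medium is neutral, so loss of water to the chalcone is not expected.

Step 6
Reactants: 9 1,3-bis(6-bromo-2,3,4-trimethoxyphenyl)propane-1,3-dione
Product: 10 2-(6-bromo-2,3,4-trimethoxyphenyl)-5,6,7-trimethoxy-4H-chromen-4-one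
Conditions: CuI (10 mol %), N,N'-dimethylethylenediamine (20 mol %), K2CO3 (2 equiv), degassed DMF, 100 °C, argon
Reagents that add atoms: none
Why: This is an intramolecular Ullmann-type C–O coupling, the known copper-catalysed O-arylation of 1-(2-haloaryl)-1,3-diketones to chromones and flavones. K2CO3 converts 9 into its enolate, which binds diamine-ligated monovalent copper through oxygen; the metal inserts into the C–Br bond ortho to the bound carbonyl unit to give a trivalent copper aryl, and C–O reductive elimination forms O1–C8a and returns monovalent copper. Ring C closes as a six-membered ring by attack of the distal enolate oxygen on the aryl carbon, with the leaving bromide outside the new ring (formally a 6-exo closure at an sp2 carbon within the coordination sphere of copper). Attack by the central carbon or by the proximal oxygen would give a four-membered ring, which settles O- against C-arylation. The two aryl groups of 9 are identical, so either oxygen with either bromide gives the same flavone and no site selectivity is required. The reaction should stop after one closure: no enolate remains once ring C exists, the ring B bromide has neither an ortho carbonyl nor a nucleophile within reach, and the N,N'-dimethylated diamine is a poor partner for N-arylation. The ortho carbonyl offsets the electron-rich character of the bromoarene toward insertion. No stereocentre is formed.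

Step 7
Reactants: 10 2-(6-bromo-2,3,4-trimethoxyphenyl)-5,6,7-trimethoxy-4H-chromen-4-one
Product: 11 5,6,7-trimethoxy-2-[2,3,4-trimethoxy-6-(4,4,5,5-tetramethyl-1,3,2-dioxaborolan-2-yl)phenyl]-4H-chromen-4-one
Conditions: B2pin2 (1.5 equiv), Pd2(dba)3 (2.5 mol %), XPhos (10 mol %), KOAc (3 equiv), 1,4-dioxane, 100 °C
Reagents that add atoms: bis(pinacolato)diboron, CC1(C)OB(OC1(C)C)B1OC(C)(C)C(C)(C)O1
Why: Miyaura borylation; the bulky electron-rich biarylphosphine should promote insertion of zerovalent palladium into the hindered, electron-rich C–Br bond, and KOAc is too weak a base to open the pyranone or to drive Suzuki homocoupling.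

Step 8
Reactants: 11 5,6,7-trimethoxy-2-[2,3,4-trimethoxy-6-(4,4,5,5-tetramethyl-1,3,2-dioxaborolan-2-yl)phenyl]-4H-chromen-4-one
Product: 12 2-(6-hydroxy-2,3,4-trimethoxyphenyl)-5,6,7-trimethoxy-4H-chromen-4-one
Conditions: NaBO3·4H2O (3 equiv), THF/H2O (1:1), rt
Reagents that add atoms: NaBO3·4H2O (sodium perborate tetrahydrate), [Na+].[O-]OB=O.O.O.O.O (phenol oxygen)
Why: Oxidation of an arylboronic ester to the phenol by 1,2-shift of the aryl group from boron to oxygen in the peroxoborate adduct; perborate is weakly basic and should not epoxidise or cleave the pyranone, and any opening and reclosure of ring C at this stage would return 12, because the opened diketone would carry two identical aryl groups.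

Step 9
Reactants: 12 2-(6-hydroxy-2,3,4-trimethoxyphenyl)-5,6,7-trimethoxy-4H-chromen-4-one
Product: 13 5-hydroxy-2-(6-hydroxy-2,3,4-trimethoxyphenyl)-6,7-dimethoxy-4H-chromen-4-one (5,6'-dihydroxy-6,7,2',3',4'-pentamethoxyflavone)
Conditions: BCl3 (3 equiv, 1 M in CH2Cl2), CH2Cl2, −78 to 0 °C; then H2O
Reagents that add atoms: none
Why: Chelation-controlled ether cleavage; BCl3 binds the C4 carbonyl, the peri 5-methoxy oxygen completes a six-membered boron chelate and chloride removes its methyl group, whereas the other five methyl ethers have no carbonyl neighbour; one further equivalent is taken up by the 6'-hydroxyl and released on hydrolysis.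

## Compound list

1 | 5-bromo-1,2,3-trimethoxybenzene | COc1cc(Br)cc(OC)c1OC | starting material
2 | dichloromethyl methyl ether | COC(Cl)Cl | starting material
3 | 6-bromo-2,3,4-trimethoxybenzaldehyde | COc1cc(Br)c(C=O)c(OC)c1OC | intermediate
4 | methylmagnesium bromide | C[Mg]Br | starting material
5 | racemic 1-(6-bromo-2,3,4-trimethoxyphenyl)ethan-1-ol | COc1cc(Br)c(C(C)O)c(OC)c1OC | intermediate
6 | 1-(6-bromo-2,3,4-trimethoxyphenyl)ethan-1-one | COc1cc(Br)c(C(C)=O)c(OC)c1OC | intermediate
7 | lithium 1-(6-bromo-2,3,4-trimethoxyphenyl)ethen-1-olate (lithium enolate of 6) | COc1cc(Br)c(C(=C)O[Li])c(OC)c1OC | intermediate (not isolated)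
8 | racemic 1,3-bis(6-bromo-2,3,4-trimethoxyphenyl)-3-hydroxypropan-1-one | COc1cc(Br)c(C(O)CC(=O)c2c(Br)cc(OC)c(OC)c2OC)c(OC)c1OC | intermediate
9 | 1,3-bis(6-bromo-2,3,4-trimethoxyphenyl)propane-1,3-dione | COc1cc(Br)c(C(=O)CC(=O)c2c(Br)cc(OC)c(OC)c2OC)c(OC)c1OC | intermediate
10 | 2-(6-bromo-2,3,4-trimethoxyphenyl)-5,6,7-trimethoxy-4H-chromen-4-one | COc1cc(Br)c(-c2cc(=O)c3c(OC)c(OC)c(OC)cc3o2)c(OC)c1OC | intermediate
11 | 5,6,7-trimethoxy-2-[2,3,4-trimethoxy-6-(4,4,5,5-tetramethyl-1,3,2-dioxaborolan-2-yl)phenyl]-4H-chromen-4-one | COc1cc(B2OC(C)(C)C(C)(C)O2)c(-c2cc(=O)c3c(OC)c(OC)c(OC)cc3o2)c(OC)c1OC | intermediate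
12 | 2-(6-hydroxy-2,3,4-trimethoxyphenyl)-5,6,7-trimethoxy-4H-chromen-4-one | COc1cc(O)c(-c2cc(=O)c3c(OC)c(OC)c(OC)cc3o2)c(OC)c1OC | intermediate
13 | 5-hydroxy-2-(6-hydroxy-2,3,4-trimethoxyphenyl)-6,7-dimethoxy-4H-chromen-4-one | COc1cc(O)c(-c2cc(=O)c3c(O)c(OC)c(OC)cc3o2)c(OC)c1OC | target

## Step count and risks

Total steps: 9. Longest linear sequence: 9 steps (1 to 13; aldehyde 3 enters twice, in steps 2 and 4).

The least certain steps, in route order, are steps 4, 6 (key), 7 and 9.

**Step 4 (aldol addition).**
- Risk: the addition may revert, or the adduct may lose water to the chalcone during quench and handling. Both partners are di-ortho-substituted, so the aldolate is crowded, and the benzylic carbinol is flanked by donor methoxy groups and ionises easily.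
- Fallback, from 3 and 6 to 9: replace the aldol by an acylation. Aldehyde 3 is oxidised (NaClO2, NaH2PO4, 2-methyl-2-butene, tBuOH/H2O) to 6-bromo-2,3,4-trimethoxybenzoic acid F1. F1 is converted with oxalyl chloride and catalytic DMF into 6-bromo-2,3,4-trimethoxybenzoyl chloride F2. Ketone 6 is C-acylated by F2 under soft enolisation (MgBr2·OEt2, iPr2NEt, CH2Cl2). This gives 9 directly and bypasses 8 and step 5.

**Step 6 (key step).**
- Risk: base-induced cleavage of the diketone (retro-Claisen by adventitious water at 100 °C) may outrun a slow insertion of copper into the electron-rich, doubly flanked C–Br bond. The second bromide may also be lost by reduction.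
- Fallback, from 3 to 10: give up the symmetry and close ring C at O1–C2 by the classical route. Aldehyde 3 is taken to acid F1 and acid chloride F2 as described for step 4. The dianion of 1-(6-hydroxy-2,3,4-trimethoxyphenyl)ethan-1-one F3 (LiN(SiMe3)2, 3 equiv, THF, −78 °C) is acylated by F2 to give 1-(6-bromo-2,3,4-trimethoxyphenyl)-3-(6-hydroxy-2,3,4-trimethoxyphenyl)propane-1,3-dione F4. Cyclodehydration of F4 (catalytic H2SO4, AcOH, 100 °C) gives 10, and steps 7 to 9 follow unchanged.

**Step 7 (borylation).**
- Risk: bromine may be replaced by hydrogen at the hindered position, and the electron-rich, ortho-substituted boronate may lose boron by protonolysis on prolonged heating.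
- Fallback, from 10 to 12: form the C6'–O bond directly by palladium-catalysed coupling with a hydroxide surrogate. Bromide 10 is coupled with (E)-benzaldoxime (Pd2(dba)3, tBuBrettPhos, Cs2CO3, DMF, 80 °C) to give (E)-benzaldehyde O-[3,4,5-trimethoxy-2-(5,6,7-trimethoxy-4-oxo-4H-chromen-2-yl)phenyl]oxime F5. F5 fragments in the same flask under the carbonate base to benzonitrile and the phenolate of 12. This bypasses 11 and step 8.

**Step 9 (demethylation).**
- Risk: cleavage may run on to the 6-methoxy group, since a boron-bound 5-oxygen can pass Lewis acid to its neighbour. The free 6'-hydroxyl forces an excess of BCl3, which blurs the stoichiometry.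
- Fallback, from 10 to 13: change the order, so that the demethylation is done on a substrate with no free hydroxyl and little more than one equivalent of BCl3 suffices. Bromoflavone 10 is treated with BCl3 (CH2Cl2, −78 to 0 °C) to give 2-(6-bromo-2,3,4-trimethoxyphenyl)-5-hydroxy-6,7-dimethoxy-4H-chromen-4-one F6. Miyaura borylation under the conditions of step 7 gives 5-hydroxy-6,7-dimethoxy-2-[2,3,4-trimethoxy-6-(4,4,5,5-tetramethyl-1,3,2-dioxaborolan-2-yl)phenyl]-4H-chromen-4-one F7. Oxidation of F7 with NaBO3·4H2O gives 13.

## Further compounds

F1 | step 4 | 6-bromo-2,3,4-trimethoxybenzoic acid | COc1cc(Br)c(C(=O)O)c(OC)c1OC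
F2 | step 4 | 6-bromo-2,3,4-trimethoxybenzoyl chloride | COc1cc(Br)c(C(=O)Cl)c(OC)c1OC
F3 | step 6 | 1-(6-hydroxy-2,3,4-trimethoxyphenyl)ethan-1-one | COc1cc(O)c(C(C)=O)c(OC)c1OC
F4 | step 6 | 1-(6-bromo-2,3,4-trimethoxyphenyl)-3-(6-hydroxy-2,3,4-trimethoxyphenyl)propane-1,3-dione | COc1cc(Br)c(C(=O)CC(=O)c2c(O)cc(OC)c(OC)c2OC)c(OC)c1OC
F5 | step 7 | (E)-benzaldehyde O-[3,4,5-trimethoxy-2-(5,6,7-trimethoxy-4-oxo-4H-chromen-2-yl)phenyl]oxime | COc1cc(O/N=C/c2ccccc2)c(-c2cc(=O)c3c(OC)c(OC)c(OC)cc3o2)c(OC)c1OC
F6 | step 9 | 2-(6-bromo-2,3,4-trimethoxyphenyl)-5-hydroxy-6,7-dimethoxy-4H-chromen-4-one | COc1cc(Br)c(-c2cc(=O)c3c(O)c(OC)c(OC)cc3o2)c(OC)c1OC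
F7 | step 9 | 5-hydroxy-6,7-dimethoxy-2-[2,3,4-trimethoxy-6-(4,4,5,5-tetramethyl-1,3,2-dioxaborolan-2-yl)phenyl]-4H-chromen-4-one | COc1cc(B2OC(C)(C)C(C)(C)O2)c(-c2cc(=O)c3c(O)c(OC)c(OC)cc3o2)c(OC)c1OC
A1 | alternative 1 | 3-[2-(benzyloxy)-4,5,6-trimethoxyphenyl]-1-(2-hydroxy-4,5,6-trimethoxyphenyl)prop-2-yn-1-one | COc1cc(O)c(C(=O)C#Cc2c(OCc3ccccc3)cc(OC)c(OC)c2OC)c(OC)c1OC
A2 | alternative 1 | 3,4,5-trimethoxy-2-(trimethylsilyl)phenyl trifluoromethanesulfonate | COc1cc(OS(=O)(=O)C(F)(F)F)c([Si](C)(C)C)c(OC)c1OC
A3 | alternative 1 | 3-[2-(benzyloxy)-4,5,6-trimethoxyphenyl]prop-2-ynoic acid | OC(=O)C#Cc1c(OCc2ccccc2)cc(OC)c(OC)c1OC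
A4 | alternative 2 | hexamethoxychromeno[4,3-b]chromene-6,7-dione (lactone-bridged flavone) | COc1cc2oc(=O)c3c(=O)c4c(OC)c(OC)c(OC)cc4oc3c2c(OC)c1OC
A5 | alternative 2 | 4-hydroxy-5,6,7-trimethoxy-2H-chromen-2-one | COc1cc2oc(=O)cc(O)c2c(OC)c1OC
A6 | alternative 2 | 6-bromo-2,3,4-trimethoxybenzoyl chloride | COc1cc(Br)c(C(=O)Cl)c(OC)c1OC
A7 | alternative 2 | 2-(6-hydroxy-2,3,4-trimethoxyphenyl)-5,6,7-trimethoxy-4-oxo-4H-chromene-3-carboxylic acid | COc1cc(O)c(-c2oc3cc(OC)c(OC)c(OC)c3c(=O)c2C(=O)O)c(OC)c1OC
A8 | alternative 3 | 2-[2-(benzyloxy)-4,5,6-trimethoxyphenyl]-5,6,7-trimethoxy-4H-chromen-4-one | COc1cc(OCc2ccccc2)c(-c2cc(=O)c3c(OC)c(OC)c(OC)cc3o2)c(OC)c1OC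
A9 | alternative 3 | (2Z)-3-[2-(benzyloxy)-4,5,6-trimethoxyphenyl]-3-(3,4,5-trimethoxyphenoxy)prop-2-enoic acid | OC(=O)/C=C(\Oc1cc(OC)c(OC)c(OC)c1)c1c(OCc2ccccc2)cc(OC)c(OC)c1OC
A10 | alternative 3 | 3,4,5-trimethoxyphenol | COc1cc(O)cc(OC)c1OC
A11 | alternative 3 | methyl 3-[2-(benzyloxy)-4,5,6-trimethoxyphenyl]prop-2-ynoate | COC(=O)C#Cc1c(OCc2ccccc2)cc(OC)c(OC)c1OC
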